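## Structural features

Lophirachalcone (35) is made of four C6–C3–C6 units. Ring A (2,4-dihydroxyphenyl) carries the ketone of an E-enone whose β-carbon sits on C5 of ring B, the benzo ring of a 2,3-dihydrobenzofuran (ring C: O1, C2, C3). C2 bears ring D (4-hydroxyphenyl) and C3 bears the methine carbon Cm, which carries ring E (2,4-dihydroxyphenyl) and ring F; C2, C3 and Cm are contiguous (2R,3R,R), with C2/C3 trans. Ring F is a resorcinol substituted at both positions ortho/para to its hydroxyls: by Cm on one side and by C2′ of the tetrahydrofuran ring G (O1′, C2′–C5′) on the other. Ring G holds four contiguous stereocentres: C2′ (ring F, R), C3′ (4-hydroxybenzyl, ring J, S), C4′ (2,4-dihydroxybenzoyl, ring I, S) and C5′ (4-hydroxyphenyl, ring H, S), arranged 2′,3′-cis, 3′,4′-trans, 4′,5′-trans, 2′,5′-cis. Fragile points are the 2′-hydroxychalcone (reducible, cyclizes to a flavanone), the C2′–O1′ bond (a benzylic ether activated by two oxygens of ring F, which ionizes under acid and would relax to the 2′,3′-trans epimer), the C5′–O1′ bond (β to the ring I ketone, retro-oxa-Michael) and eleven phenols. C4′ is enolizable but already sits trans to both neighbours, whereas the cis C2′/C3′ relationship cannot be reached by equilibration; this, and the fact that ring F insulates the two stereo-arrays from each other, is the real difficulty. The key step exploits that in ring G the carbon C2′ is benzylic to a donor ring, C4′ is α to a carbonyl, the two are 1,3-related through C3′, and O1′–C5′ is an aromatic aldehyde in disguise: C2′–C3′–C4′ is the latent 1,3-dipole of a donor–acceptor cyclopropane.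

## Logic of the disconnections

**35 ⇒ 34 ⇒ 32 + 33.** Eleven O–Si bonds are added (34), then the bond between C5 of ring B and the enone β-carbon is cut. This keeps the reducible, base-sensitive enone and ring A out of the whole sequence. The demand is a Heck reaction on an electron-rich aryl chloride in the presence of everything else, and a final deprotection that is neither acidic nor strongly basic.

**32 ⇒ 30 + 5, and 30 ⇒ 29 ⇒ 27 ⇒ 25.** The bond between the C4′ carbonyl and ring I is cut (acyl substitution on an N-methoxy-N-methylamide). Backwards, the benzylic CH2 of ring J is returned to a ketone and C4′ to a geminal diester. This removes one aryl ring and turns C4′ into a non-stereogenic malonate carbon. The demand is that the two esters of 25 be told apart (lactonization onto the reduced ketone in 27 does this) and that C4′ end trans to both neighbours, which thermodynamics grants.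

**25 ⇒ 23 + 24 (key).** O1′–C2′ and C4′–C5′ are cut. Ring G with C2′, C3′ and C5′ defined falls back to a trans-cyclopropane and an achiral aldehyde; four stereocentres reduce to two. The demand is clean inversion at C2′, cleavage of the C2′–C4′ bond only, and cis closure across O1′.

**23 ⇒ 21 + 22.** The two cyclopropane bonds to the malonate carbon (C2′–C4′ and C3′–C4′) are cut. This leaves a flat E-enone. The demand is enantiofacial control of a Michael-initiated ring closure by the catalyst alone, because the existing stereocentres are remote.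

**21 ⇒ 18 + 20.** The bond between ring F and C2′ is cut (aryl–vinyl). The ring F bromide of 18 is the only handle needed, and the ring B chloride must stay inert.

**18 ⇒ 16.** O1–C2 of ring C is cut. The ring closes by ionization at C2, so the carbinol configuration of 16 is irrelevant and C2 is relayed from C3 (trans). The demand is that only the ring B phenol be free, so the ring F phenol is silylated first.

**16 ⇒ 15 ⇒ 12 + 14.** The C2–ring D bond is cut; a lactol serves as the aldehyde.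

**12 ⇒ 7 + 10 (via 11).** The C3–Cm bond is cut. An ortho-quinone methide on ring F and an arylacetaldehyde enamine set Cm by catalyst control. C3 follows thermodynamically, because the trans-3,4 lactol closed through the ring F oxygen is the C3/Cm relationship of 35 (closure through ring E would require the cis isomer).

**7 ⇒ 5 + 4.** The Cm–ring E bond is cut (Grignard addition); the C–S bond is only an activating device.

**Building blocks.** 10 ⇒ 9 ⇒ 8 (C=C cleavage); 20 ⇒ 14 + 19 and 33 ⇒ 5 + 19 (acyl–aryl bonds); 5 ⇒ 2 and 14 ⇒ 13 (C–Mg bonds; each organomagnesium is made once and feeds several steps); 2 ⇒ 1 and 4 ⇒ 3 (O–Si bonds). All ends are commercial: 1, 3, 8, 13, 19, 22, 24.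

## Other disconnections considered

**Alternative 1:** (the first that comes to mind, and the biogenetic one) Cut the Cm–ring F bond. Forward key step: acid-promoted Friedel–Crafts alkylation of the ring G-bearing resorcinol ether A1 by the ortho-quinone methide generated from carbinol A2.
- The acid that ionizes A2 also ionizes the C2′–O1′ bond of A1, whose cation is better stabilized, so the 2′,3′-cis relationship would drift to trans.
- Cm would be created next to C3 by open-chain 1,2-induction only, with two nearly identical aryl groups on the cation.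
- The chosen plan sets Cm by catalyst control before ring G exists and never exposes ring G to acid.

**Alternative 2:** Cut the C2′–ring F bond. Forward key step: addition of 18, metalated at its C–Br bond, to lactone A3, then ionic deoxygenation at the new hemiketal carbon (Et3SiH, BF3·OEt2). Hydride delivery anti to the C3′ benzyl group should give the 2′,3′-cis ring, so the stereochemical logic is sound.
- A3 needs three contiguous stereocentres from a separate sequence with its own asymmetric step.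
- Its ring I ketone competes with the lactone for the nucleophile.
- Ring G of 32, a 2-aryl tetrahydrofuran with two donor oxygens on the aryl ring, would be exposed to BF3 and silane, conditions that favour reductive ring opening.
- The chosen route reaches the same ring from two flat precursors under catalytic Lewis acid.

**Alternative 3:** Cut C2′–C3′ and C4′–C5′. Forward key step: C–C opening of trans-oxirane A4 to a carbonyl ylide and 1,3-dipolar cycloaddition to enone A5, which would give ring G with all substituents in one step.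
- The two ylide termini (ring F side, ring H side) are electronically too similar to fix the regiochemistry.
- The 2′,3′-cis relationship would need endo/exo control.
- There is no handle for absolute control, and unactivated diaryloxiranes open only under forcing conditions.
- In the chosen plan the polarity of the cyclopropane fixes regiochemistry and its configuration is transferred.

Key step: step 15

Remark: TBS = tert-butyldimethylsilyl (TBSO its ether); ring and atom labels of 35 are used for all intermediates; ArL is the aryl group of 18 attached through the carbon that carries Br. The two arylmagnesium reagents 5 and 14 are each prepared once as titrated THF stock solutions and drawn on by the later steps. The sense of induction in steps 7 and 14 is assigned from the accepted shielding models, and the antipodal or pseudo-enantiomeric catalyst would be used if the first run shows the opposite sense.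

## Steps

Step 1
Reactants: 1 4-bromobenzene-1,3-diol
Product: 2 1-bromo-2,4-bis(TBSO)benzene
Conditions: TBSCl (2.3 equiv), imidazole (3 equiv), DMF, 0 °C to rt
Reagents that add atoms: tert-butyldimethylsilyl chloride, CC(C)(C)[Si](C)(C)Cl
Why: Imidazole-mediated O-silylation of both phenols; no stereocentre is involved.

Step 2
Reactants: 3 5-bromo-2,4-dihydroxybenzaldehyde
Product: 4 5-bromo-4-(TBSO)-2-hydroxybenzaldehyde
Conditions: TBSCl (1.05 equiv), imidazole (1.2 equiv), CH2Cl2, −20 °C to 0 °C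
Reagents that add atoms: tert-butyldimethylsilyl chloride, CC(C)(C)[Si](C)(C)Cl
Why: The 2-OH is held in a hydrogen bond to the formyl group, so O-silylation should occur at the 4-OH; the free 2-OH is kept for quinone-methide generation in step 7.

Step 3
Reactants: 2 1-bromo-2,4-bis(TBSO)benzene
Product: 5 [2,4-bis(TBSO)phenyl]magnesium bromide (titrated THF stock solution)
Conditions: Mg turnings (1.3 equiv, activated with I2), THF, 40 °C; titration; kept under argon at 0 °C
Reagents that add atoms: magnesium, [Mg]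
Why: Insertion of magnesium into the aryl C–Br bond (Grignard reagent formation); the arylmagnesium is chosen over the aryllithium, which would be prone to silyl migration from the ortho oxygen to carbon, and the one batch is sized to serve steps 4, 19 and 20.

Step 4
Reactants: 5 [2,4-bis(TBSO)phenyl]magnesium bromide; 4 5-bromo-4-(TBSO)-2-hydroxybenzaldehyde
Product: 7 rac-4-bromo-2-{[2,4-bis(TBSO)phenyl](4-methylbenzenesulfonyl)methyl}-5-(TBSO)phenol, via benzhydrol 6 (not isolated)
Conditions: 5 (2.2 equiv, THF solution), 4, THF, −20 °C to rt; aq NH4Cl; crude 6, p-TolSO2Na, aq HCl, CH2Cl2, rt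
Reagents that add atoms: sodium 4-methylbenzenesulfinate, Cc1ccc(cc1)S(=O)[O-].[Na+]
Why: Grignard addition to the aldehyde (one equivalent is spent on the phenol) gives the 2-hydroxybenzhydrol, which ionizes under mild acid and is captured at sulfur by the sulfinate (sulfone formation through the ortho-quinone methide); the new centre is racemic and is erased in step 7.

Step 5
Reactants: 8 2-allyl-4-chlorophenol
Product: 9 2-allyl-4-chloro-1-(methoxymethoxy)benzene
Conditions: MOMCl, i-Pr2NEt, CH2Cl2, 0 °C to rt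
Reagents that add atoms: chloromethyl methyl ether, COCCl
Why: O-alkylation of the phenol to the methoxymethyl acetal, which survives base and organometallics and falls off under the acid of step 11.

Step 6
Reactants: 9 2-allyl-4-chloro-1-(methoxymethoxy)benzene
Product: 10 2-[5-chloro-2-(methoxymethoxy)phenyl]acetaldehyde
Conditions: OsO4 (2 mol%), NaIO4 (4 equiv), 2,6-lutidine, 1,4-dioxane/H2O (3:1), rt
Reagents that add atoms: sodium periodate, [Na+].[O-]I(=O)(=O)=O
Why: Lemieux–Johnson cleavage of the terminal alkene; lutidine suppresses over-oxidation, and the sensitive arylacetaldehyde is used without storage.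

Step 7
Reactants: 7 rac-4-bromo-2-{[2,4-bis(TBSO)phenyl](4-methylbenzenesulfonyl)methyl}-5-(TBSO)phenol; 10 2-[5-chloro-2-(methoxymethoxy)phenyl]acetaldehyde
Product: 12 (3R,4S)-6-bromo-4-[2,4-bis(TBSO)phenyl]-7-(TBSO)-3-[5-chloro-2-(methoxymethoxy)phenyl]-3,4-dihydro-2H-chromen-2-ol (3,4-trans; C2 anomers), via ortho-quinone methide 11 (not isolated)
Conditions: 10 (2 equiv), (R)-α,α-diphenylprolinol trimethylsilyl ether (20 mol%), K2CO3 (1.5 equiv), CH2Cl2, 0 °C to rt
Reagents that add atoms: none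
Why: Base expels the sulfinate to give 11, which undergoes the amine-catalysed formal (4+2) annulation (Michael addition of the enamine of 10 to the quinone-methide carbon, then hemiacetalization by the ring F phenoxide). The catalyst shields one enamine face and so fixes Cm (C4 of the chromanol). The enolizable C3 settles trans to the C4 aryl group in the six-membered lactol, which is the C3/Cm relationship of 35.

Step 8
Reactants: 13 (4-bromophenoxy)(tert-butyl)dimethylsilane
Product: 14 [4-(TBSO)phenyl]magnesium bromide (titrated THF stock solution)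
Conditions: Mg turnings (1.3 equiv, activated with I2), THF, 40 °C; titration; kept under argon at 0 °C
Reagents that add atoms: magnesium, [Mg]
Why: Insertion of magnesium into the aryl C–Br bond (Grignard reagent formation); the aryl silyl ether is inert to the reagent, and the one batch is sized to serve steps 9 and 12.

Step 9
Reactants: 12 (3R,4S)-chromanol of step 7; 14 [4-(TBSO)phenyl]magnesium bromide
Product: 15 (2R,3S)-3-[5-bromo-2-hydroxy-4-(TBSO)phenyl]-3-[2,4-bis(TBSO)phenyl]-2-[5-chloro-2-(methoxymethoxy)phenyl]-1-[4-(TBSO)phenyl]propan-1-ol (C1 epimers)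
Conditions: 14 (3.5 equiv, THF solution), 12, THF, −40 °C to 0 °C; aq NH4Cl
Reagents that add atoms: none
Why: Grignard addition to the open hydroxy-aldehyde form of the lactol (the first equivalent deprotonates the lactol), run cold to keep the α-aryl centre from enolizing; the carbinol configuration does not matter because C2 is ionized in step 11.

Step 10
Reactants: 15 (2R,3S)-propan-1-ol of step 9
Product: 16 (2R,3R)-3-[5-bromo-2,4-bis(TBSO)phenyl]-3-[2,4-bis(TBSO)phenyl]-2-[5-chloro-2-(methoxymethoxy)phenyl]-1-[4-(TBSO)phenyl]propan-1-ol (C1 epimers)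
Conditions: TBSCl (1.3 equiv), imidazole (2.5 equiv), DMF, 0 °C
Reagents that add atoms: tert-butyldimethylsilyl chloride, CC(C)(C)[Si](C)(C)Cl
Why: The phenol silylates far faster than the hindered secondary benzylic alcohol; capping the ring F phenol removes the only competitor (six-membered chroman closure) for the cyclization of step 11.

Step 11
Reactants: 16 (2R,3R)-propan-1-ol of step 10
Product: 18 (2R,3R)-3-{(R)-[5-bromo-2,4-bis(TBSO)phenyl][2,4-bis(TBSO)phenyl]methyl}-5-chloro-2-[4-(TBSO)phenyl]-2,3-dihydro-1-benzofuran, via free phenol 17 (not isolated)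
Conditions: p-TsOH·H2O (0.3 equiv), MeOH/CH2Cl2 (1:4), rt
Reagents that add atoms: none
Why: Acid removes the phenolic methoxymethyl acetal and ionizes the para-silyloxybenzylic alcohol. The ring B phenol captures the quinone-methide-type cation in a 5-exo cycloetherification, and ring D settles anti to the bulky C3 substituent, which gives the 2,3-trans ring; C3 and Cm are untouched.

Step 12
Reactants: 14 [4-(TBSO)phenyl]magnesium bromide; 19 N-methoxy-N-methylacrylamide
Product: 20 1-[4-(TBSO)phenyl]prop-2-en-1-one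
Conditions: 14 (THF solution), 19 (0.9 equiv), THF, −78 °C; inverse quench into cold 1 M HCl
Reagents that add atoms: none
Why: Acyl substitution on an N-methoxy-N-methylamide stops at the ketone because the chelated tetrahedral intermediate survives until work-up; the acidic inverse quench keeps the liberated amine from adding to the enone.

Step 13
Reactants: 18 aryl bromide of step 11; 20 1-[4-(TBSO)phenyl]prop-2-en-1-one
Product: 21 (E)-3-(ArL)-1-[4-(TBSO)phenyl]prop-2-en-1-one
Conditions: 20 (1.5 equiv), Pd(OAc)2 (5 mol%), P(o-tol)3 (12 mol%), Et3N (2 equiv), DMF, 90 °C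
Reagents that add atoms: none
Why: Mizoroki–Heck reaction of the ring F bromide; syn insertion and syn β-hydride elimination give the E-enone, and the ring B chloride is inert to this catalyst.

Step 14
Reactants: 21 enone of step 13; 22 dimethyl 2-bromomalonate
Product: 23 dimethyl (2S,3R)-2-(ArL)-3-[4-(TBSO)benzoyl]cyclopropane-1,1-dicarboxylate (aryl and aroyl trans)
Conditions: 22 (1.5 equiv), N-(9-anthracenylmethyl)cinchonidinium bromide (10 mol%), K2CO3 (3 equiv, solid), toluene, 0 °C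
Reagents that add atoms: none
Why: Michael-initiated ring closure under chiral phase-transfer catalysis: the ammonium-bound bromomalonate anion adds to the β-carbon (the future C2′) on one enone face, then the enolate displaces bromide (3-exo-tet) to give the trans cyclopropane. The catalyst alone sets the future C2′ and C3′, because the existing stereocentres are remote.

Step 15
Reactants: 23 cyclopropane of step 14; 24 4-(TBSO)benzaldehyde
Product: 25 dimethyl 2′-(ArL)-3′-[4-(TBSO)benzoyl]-5′-[4-(TBSO)phenyl]oxolane-4′,4′-dicarboxylate (ring G numbering of 35; 2′,3′-cis and 2′,5′-cis; absolute configuration as in 35)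
Conditions: 24 (3 equiv), Sn(OTf)2 (20 mol%), CH2Cl2, −30 °C to 0 °C
Reagents that add atoms: none
Why: Sn(OTf)2 binds the geminal diester in a bidentate way and polarizes the C2′–C4′ bond; the carbonyl oxygen of 24 attacks the benzylic donor carbon C2′ from the side opposite to the departing malonate carbon (SN2-like, through a tight ion pair), so C2′ is inverted and the trans aryl/aroyl relationship of 23 becomes the 2′,3′-cis relationship of ring G. The O-alkylated aldehyde (an oxocarbenium ion) is then attacked at C5′ by the malonate enolate bound to Sn(OTf)2. The closest known reaction type is the Lewis-acid-catalysed (3+2) annulation of 2-arylcyclopropane-1,1-dicarboxylates with aldehydes to 2,5-cis tetrahydrofurans, which is stereospecific with inversion at the donor carbon and tolerates a substituent on the third ring carbon. Ring G is closed by the C4′–C5′ bond in a 5-(enolexo)-endo-trig aldol-type mode, after the intermolecular C2′–O1′ bond. C2′ is controlled by stereospecific inversion; C5′ by the envelope transition state in which ring H and ring F are both pseudo-equatorial (2′,5′-cis); C3′ is carried over from 23; C4′ is not yet stereogenic. The step needs cleavage of the C2′–C4′ bond only, which is secured by chelation of the geminal diester and by the donor ring on C2′ (the C3′ ketone is a weaker, monodentate acceptor). It also needs configurational memory at C2′, which is supported by the inductive pull of the C3′ aroyl group, by silyl rather than alkyl ethers on ring F and by low temperature.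

Step 16
Reactants: 25 tetrahydrofuran keto diester of step 15
Product: 27 methyl 6-(ArL)-2-oxo-4,8-bis[4-(TBSO)phenyl]-3,7-dioxabicyclo[3.3.0]octane-1-carboxylate (cis-fused lactone; C4 epimers; C2′, C3′, C5′ as in 25), via hydroxy diester 26 (not isolated)
Conditions: NaBH4 (3 equiv), THF/MeOH (4:1), 0 °C to rt
Reagents that add atoms: none
Why: Hydride reduces the only ketone and the alkoxide lactonizes onto the cis ester of the geminal pair (5-exo-trig acyl substitution). This tells the two esters apart and turns the benzylic C–O bond into a benzylic carboxylate; the carbinol configuration does not matter.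

Step 17
Reactants: 27 lactone of step 16
Product: 29 methyl 2′-(ArL)-3′-[4-(TBSO)benzyl]-5′-[4-(TBSO)phenyl]oxolane-4′-carboxylate (C4′ epimers; other centres as in 35), via malonic half-acid 28 (not isolated)
Conditions: H2 (1 atm), Pd(OH)2/C, EtOAc/AcOH (20:1), rt; filter; toluene, 100 °C
Reagents that add atoms: none
Why: Hydrogenolysis of the benzylic lactone C–O bond (a benzylic carboxylate, far more labile than the ring ethers) unveils the ring J benzyl group and a malonic half-acid, which loses CO2 on heating. C4′ forms as an epimer mixture that is corrected in step 19.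

Step 18
Reactants: 29 methyl ester of step 17
Product: 30 N-methoxy-N-methyl 2′-(ArL)-3′-[4-(TBSO)benzyl]-5′-[4-(TBSO)phenyl]oxolane-4′-carboxamide (C4′ epimers)
Conditions: MeNHOMe·HCl (5 equiv), i-PrMgCl (10 equiv), THF, −20 °C to rt
Reagents that add atoms: N,O-dimethylhydroxylamine hydrochloride, CNOC.Cl
Why: Aminolysis of the methyl ester by ClMgN(OMe)Me formed in the flask gives the N-methoxy-N-methylamide needed for a single acyl substitution.

Step 19
Reactants: 5 [2,4-bis(TBSO)phenyl]magnesium bromide; 30 N-methoxy-N-methylamide of step 18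
Product: 32 [2,4-bis(TBSO)phenyl] ketone (2′R,3′S,4′S,5′S)-2′-(ArL)-3′-[4-(TBSO)benzyl]-5′-[4-(TBSO)phenyl]oxolan-4′-yl methanone, via epimeric ketone mixture 31 (not isolated)
Conditions: 5 (4 equiv, THF solution), 30, THF, 0 °C to rt; aq NH4Cl; then DBU (0.5 equiv), CH2Cl2, rt
Reagents that add atoms: none
Why: Acyl substitution on the N-methoxy-N-methylamide gives the ring I ketone without over-addition. DBU then equilibrates the only enolizable centre, C4′, to the isomer with the aroyl group trans to both the C3′ benzyl and the C5′ aryl group (thermodynamic control), which is the configuration of 35.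

Step 20
Reactants: 5 [2,4-bis(TBSO)phenyl]magnesium bromide; 19 N-methoxy-N-methylacrylamide
Product: 33 1-[2,4-bis(TBSO)phenyl]prop-2-en-1-one
Conditions: 5 (THF solution), 19 (0.9 equiv), THF, −78 °C; inverse quench into cold 1 M HCl
Reagents that add atoms: none
Why: Same acyl substitution as in step 12; the chelated tetrahedral intermediate prevents over-addition, and the acidic inverse quench protects the aryl vinyl ketone from the liberated amine.

Step 21
Reactants: 32 aryl chloride ketone of step 19; 33 1-[2,4-bis(TBSO)phenyl]prop-2-en-1-one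
Product: 34 undeca-O-TBS-lophirachalcone
Conditions: 33 (3 equiv), Pd2(dba)3 (5 mol%), P(t-Bu)3 (12 mol%), Cy2NMe (1.5 equiv), 1,4-dioxane, 90 °C
Reagents that add atoms: none
Why: Mizoroki–Heck reaction of the ring B chloride, for which the bulky electron-rich phosphine enables oxidative addition; the E-enone forms by syn insertion and syn β-hydride elimination, and the hindered amine base leaves the aryl silyl ethers alone.

Step 22
Reactants: 34 undeca-O-TBS-lophirachalcone
Product: 35 lophirachalcone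
Conditions: TBAF (14 equiv), AcOH (14 equiv), THF, 0 °C
Reagents that add atoms: none
Why: Fluoride cleaves all eleven aryl silyl ethers. The acetic acid buffer keeps the phenoxide concentration low, so the 2′-hydroxychalcone should not close to a flavanone and ring G should not open by retro-oxa-Michael or quinone-methide pathways; no stereocentre is touched.

## Compound list

1 | 4-bromobenzene-1,3-diol | Oc1ccc(Br)c(O)c1 | starting material
2 | 1-bromo-2,4-bis(TBSO)benzene | Brc1ccc(O[Si](C)(C)C(C)(C)C)cc1O[Si](C)(C)C(C)(C)C | intermediate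
3 | 5-bromo-2,4-dihydroxybenzaldehyde | O=Cc1cc(Br)c(O)cc1O | starting material
4 | 5-bromo-4-(TBSO)-2-hydroxybenzaldehyde | O=Cc1cc(Br)c(O[Si](C)(C)C(C)(C)C)cc1O | intermediate
5 | [2,4-bis(TBSO)phenyl]magnesium bromide (titrated THF stock solution) | Br[Mg]c1ccc(O[Si](C)(C)C(C)(C)C)cc1O[Si](C)(C)C(C)(C)C | intermediate
6 | rac-4-bromo-2-{[2,4-bis(TBSO)phenyl](hydroxy)methyl}-5-(TBSO)phenol (benzhydrol, formed in the flask) | OC(c1ccc(O[Si](C)(C)C(C)(C)C)cc1O[Si](C)(C)C(C)(C)C)c1cc(Br)c(O[Si](C)(C)C(C)(C)C)cc1O | intermediate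
7 | rac-4-bromo-2-{[2,4-bis(TBSO)phenyl](4-methylbenzenesulfonyl)methyl}-5-(TBSO)phenol | Cc1ccc(cc1)S(=O)(=O)C(c1ccc(O[Si](C)(C)C(C)(C)C)cc1O[Si](C)(C)C(C)(C)C)c1cc(Br)c(O[Si](C)(C)C(C)(C)C)cc1O | intermediate
8 | 2-allyl-4-chlorophenol | C=CCc1cc(Cl)ccc1O | starting material
9 | 2-allyl-4-chloro-1-(methoxymethoxy)benzene | C=CCc1cc(Cl)ccc1OCOC | intermediate
10 | 2-[5-chloro-2-(methoxymethoxy)phenyl]acetaldehyde | O=CCc1cc(Cl)ccc1OCOC | intermediate
11 | 4-bromo-6-{[2,4-bis(TBSO)phenyl]methylidene}-3-(TBSO)cyclohexa-2,4-dien-1-one (ortho-quinone methide, formed in the flask) | O=C1C=C(O[Si](C)(C)C(C)(C)C)C(Br)=CC1=Cc1ccc(O[Si](C)(C)C(C)(C)C)cc1O[Si](C)(C)C(C)(C)C | intermediate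
12 | (3R,4S)-6-bromo-4-[2,4-bis(TBSO)phenyl]-7-(TBSO)-3-[5-chloro-2-(methoxymethoxy)phenyl]-3,4-dihydro-2H-chromen-2-ol (C2 anomers) | Clc1ccc(OCOC)c(c1)[C@H]2[C@H](c1ccc(O[Si](C)(C)C(C)(C)C)cc1O[Si](C)(C)C(C)(C)C)c1cc(Br)c(O[Si](C)(C)C(C)(C)C)cc1OC2O | intermediate
13 | (4-bromophenoxy)(tert-butyl)dimethylsilane | Brc1ccc(O[Si](C)(C)C(C)(C)C)cc1 | starting material
14 | [4-(TBSO)phenyl]magnesium bromide (titrated THF stock solution) | Br[Mg]c1ccc(O[Si](C)(C)C(C)(C)C)cc1 | intermediate
15 | (2R,3S)-3-[5-bromo-2-hydroxy-4-(TBSO)phenyl]-3-[2,4-bis(TBSO)phenyl]-2-[5-chloro-2-(methoxymethoxy)phenyl]-1-[4-(TBSO)phenyl]propan-1-ol (C1 epimers) | Clc1ccc(OCOC)c(c1)[C@@H]([C@H](c1ccc(O[Si](C)(C)C(C)(C)C)cc1O[Si](C)(C)C(C)(C)C)c1cc(Br)c(O[Si](C)(C)C(C)(C)C)cc1O)C(O)c1ccc(O[Si](C)(C)C(C)(C)C)cc1 | intermediate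
16 | (2R,3R)-3-[5-bromo-2,4-bis(TBSO)phenyl]-3-[2,4-bis(TBSO)phenyl]-2-[5-chloro-2-(methoxymethoxy)phenyl]-1-[4-(TBSO)phenyl]propan-1-ol (C1 epimers) | Clc1ccc(OCOC)c(c1)[C@@H]([C@H](c1ccc(O[Si](C)(C)C(C)(C)C)cc1O[Si](C)(C)C(C)(C)C)c1cc(Br)c(O[Si](C)(C)C(C)(C)C)cc1O[Si](C)(C)C(C)(C)C)C(O)c1ccc(O[Si](C)(C)C(C)(C)C)cc1 | intermediate
17 | (2R,3R)-3-[5-bromo-2,4-bis(TBSO)phenyl]-3-[2,4-bis(TBSO)phenyl]-2-(5-chloro-2-hydroxyphenyl)-1-[4-(TBSO)phenyl]propan-1-ol (free phenol, formed in the flask) | Clc1ccc(O)c(c1)[C@@H]([C@H](c1ccc(O[Si](C)(C)C(C)(C)C)cc1O[Si](C)(C)C(C)(C)C)c1cc(Br)c(O[Si](C)(C)C(C)(C)C)cc1O[Si](C)(C)C(C)(C)C)C(O)c1ccc(O[Si](C)(C)C(C)(C)C)cc1 | intermediate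
18 | (2R,3R)-3-{(R)-[5-bromo-2,4-bis(TBSO)phenyl][2,4-bis(TBSO)phenyl]methyl}-5-chloro-2-[4-(TBSO)phenyl]-2,3-dihydro-1-benzofuran (ArL–Br) | Clc1ccc2c(c1)[C@@H]([C@H](c1ccc(O[Si](C)(C)C(C)(C)C)cc1O[Si](C)(C)C(C)(C)C)c1cc(Br)c(O[Si](C)(C)C(C)(C)C)cc1O[Si](C)(C)C(C)(C)C)[C@H](c1ccc(O[Si](C)(C)C(C)(C)C)cc1)O2 | intermediate
19 | N-methoxy-N-methylacrylamide | C=CC(=O)N(C)OC | starting material
20 | 1-[4-(TBSO)phenyl]prop-2-en-1-one | C=CC(=O)c1ccc(O[Si](C)(C)C(C)(C)C)cc1 | intermediate
21 | (E)-3-(ArL)-1-[4-(TBSO)phenyl]prop-2-en-1-one | Clc1ccc2c(c1)[C@@H]([C@H](c1ccc(O[Si](C)(C)C(C)(C)C)cc1O[Si](C)(C)C(C)(C)C)c1cc(/C=C/C(=O)c3ccc(O[Si](C)(C)C(C)(C)C)cc3)c(O[Si](C)(C)C(C)(C)C)cc1O[Si](C)(C)C(C)(C)C)[C@H](c1ccc(O[Si](C)(C)C(C)(C)C)cc1)O2 | intermediate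
22 | dimethyl 2-bromomalonate | COC(=O)C(Br)C(=O)OC | starting material
23 | dimethyl (2S,3R)-2-(ArL)-3-[4-(TBSO)benzoyl]cyclopropane-1,1-dicarboxylate | Clc1ccc2c(c1)[C@@H]([C@H](c1ccc(O[Si](C)(C)C(C)(C)C)cc1O[Si](C)(C)C(C)(C)C)c1cc([C@@H]3[C@@H](C(=O)c4ccc(O[Si](C)(C)C(C)(C)C)cc4)C3(C(=O)OC)C(=O)OC)c(O[Si](C)(C)C(C)(C)C)cc1O[Si](C)(C)C(C)(C)C)[C@H](c1ccc(O[Si](C)(C)C(C)(C)C)cc1)O2 | intermediate
24 | 4-(TBSO)benzaldehyde | O=Cc1ccc(O[Si](C)(C)C(C)(C)C)cc1 | starting material
25 | dimethyl 2′-(ArL)-3′-[4-(TBSO)benzoyl]-5′-[4-(TBSO)phenyl]oxolane-4′,4′-dicarboxylate (2′,3′-cis, 2′,5′-cis) | Clc1ccc2c(c1)[C@@H]([C@H](c1ccc(O[Si](C)(C)C(C)(C)C)cc1O[Si](C)(C)C(C)(C)C)c1cc([C@@H]3O[C@H](c4ccc(O[Si](C)(C)C(C)(C)C)cc4)C(C(=O)OC)(C(=O)OC)[C@@H]3C(=O)c3ccc(O[Si](C)(C)C(C)(C)C)cc3)c(O[Si](C)(C)C(C)(C)C)cc1O[Si](C)(C)C(C)(C)C)[C@H](c1ccc(O[Si](C)(C)C(C)(C)C)cc1)O2 | intermediate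
26 | dimethyl 2′-(ArL)-3′-{hydroxy[4-(TBSO)phenyl]methyl}-5′-[4-(TBSO)phenyl]oxolane-4′,4′-dicarboxylate (carbinol epimers, formed in the flask) | Clc1ccc2c(c1)[C@@H]([C@H](c1ccc(O[Si](C)(C)C(C)(C)C)cc1O[Si](C)(C)C(C)(C)C)c1cc([C@@H]3O[C@H](c4ccc(O[Si](C)(C)C(C)(C)C)cc4)C(C(=O)OC)(C(=O)OC)[C@@H]3C(O)c3ccc(O[Si](C)(C)C(C)(C)C)cc3)c(O[Si](C)(C)C(C)(C)C)cc1O[Si](C)(C)C(C)(C)C)[C@H](c1ccc(O[Si](C)(C)C(C)(C)C)cc1)O2 | intermediate
27 | methyl 6-(ArL)-2-oxo-4,8-bis[4-(TBSO)phenyl]-3,7-dioxabicyclo[3.3.0]octane-1-carboxylate (cis-fused; C4 epimers) | Clc1ccc2c(c1)[C@@H]([C@H](c1ccc(O[Si](C)(C)C(C)(C)C)cc1O[Si](C)(C)C(C)(C)C)c1cc([C@@H]3O[C@H](c4ccc(O[Si](C)(C)C(C)(C)C)cc4)[C@@](C(=O)O5)(C(=O)OC)[C@@H]3C5c3ccc(O[Si](C)(C)C(C)(C)C)cc3)c(O[Si](C)(C)C(C)(C)C)cc1O[Si](C)(C)C(C)(C)C)[C@H](c1ccc(O[Si](C)(C)C(C)(C)C)cc1)O2 | intermediate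
28 | 2′-(ArL)-4′-(methoxycarbonyl)-3′-[4-(TBSO)benzyl]-5′-[4-(TBSO)phenyl]oxolane-4′-carboxylic acid (malonic half-acid, formed in the flask) | Clc1ccc2c(c1)[C@@H]([C@H](c1ccc(O[Si](C)(C)C(C)(C)C)cc1O[Si](C)(C)C(C)(C)C)c1cc([C@@H]3O[C@H](c4ccc(O[Si](C)(C)C(C)(C)C)cc4)[C@@](C(=O)O)(C(=O)OC)[C@@H]3Cc3ccc(O[Si](C)(C)C(C)(C)C)cc3)c(O[Si](C)(C)C(C)(C)C)cc1O[Si](C)(C)C(C)(C)C)[C@H](c1ccc(O[Si](C)(C)C(C)(C)C)cc1)O2 | intermediate
29 | methyl 2′-(ArL)-3′-[4-(TBSO)benzyl]-5′-[4-(TBSO)phenyl]oxolane-4′-carboxylate (C4′ epimers) | Clc1ccc2c(c1)[C@@H]([C@H](c1ccc(O[Si](C)(C)C(C)(C)C)cc1O[Si](C)(C)C(C)(C)C)c1cc([C@@H]3O[C@H](c4ccc(O[Si](C)(C)C(C)(C)C)cc4)C(C(=O)OC)[C@@H]3Cc3ccc(O[Si](C)(C)C(C)(C)C)cc3)c(O[Si](C)(C)C(C)(C)C)cc1O[Si](C)(C)C(C)(C)C)[C@H](c1ccc(O[Si](C)(C)C(C)(C)C)cc1)O2 | intermediate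
30 | N-methoxy-N-methyl 2′-(ArL)-3′-[4-(TBSO)benzyl]-5′-[4-(TBSO)phenyl]oxolane-4′-carboxamide (C4′ epimers) | Clc1ccc2c(c1)[C@@H]([C@H](c1ccc(O[Si](C)(C)C(C)(C)C)cc1O[Si](C)(C)C(C)(C)C)c1cc([C@@H]3O[C@H](c4ccc(O[Si](C)(C)C(C)(C)C)cc4)C(C(=O)N(C)OC)[C@@H]3Cc3ccc(O[Si](C)(C)C(C)(C)C)cc3)c(O[Si](C)(C)C(C)(C)C)cc1O[Si](C)(C)C(C)(C)C)[C@H](c1ccc(O[Si](C)(C)C(C)(C)C)cc1)O2 | intermediate
31 | [2′-(ArL)-3′-[4-(TBSO)benzyl]-5′-[4-(TBSO)phenyl]oxolan-4′-yl][2,4-bis(TBSO)phenyl]methanone (C4′ epimer mixture, formed in the flask) | Clc1ccc2c(c1)[C@@H]([C@H](c1ccc(O[Si](C)(C)C(C)(C)C)cc1O[Si](C)(C)C(C)(C)C)c1cc([C@@H]3O[C@H](c4ccc(O[Si](C)(C)C(C)(C)C)cc4)C(C(=O)c4ccc(O[Si](C)(C)C(C)(C)C)cc4O[Si](C)(C)C(C)(C)C)[C@@H]3Cc3ccc(O[Si](C)(C)C(C)(C)C)cc3)c(O[Si](C)(C)C(C)(C)C)cc1O[Si](C)(C)C(C)(C)C)[C@H](c1ccc(O[Si](C)(C)C(C)(C)C)cc1)O2 | intermediate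
32 | [(2′R,3′S,4′S,5′S)-2′-(ArL)-3′-[4-(TBSO)benzyl]-5′-[4-(TBSO)phenyl]oxolan-4′-yl][2,4-bis(TBSO)phenyl]methanone | Clc1ccc2c(c1)[C@@H]([C@H](c1ccc(O[Si](C)(C)C(C)(C)C)cc1O[Si](C)(C)C(C)(C)C)c1cc([C@@H]3O[C@H](c4ccc(O[Si](C)(C)C(C)(C)C)cc4)[C@@H](C(=O)c4ccc(O[Si](C)(C)C(C)(C)C)cc4O[Si](C)(C)C(C)(C)C)[C@@H]3Cc3ccc(O[Si](C)(C)C(C)(C)C)cc3)c(O[Si](C)(C)C(C)(C)C)cc1O[Si](C)(C)C(C)(C)C)[C@H](c1ccc(O[Si](C)(C)C(C)(C)C)cc1)O2 | intermediate
33 | 1-[2,4-bis(TBSO)phenyl]prop-2-en-1-one | C=CC(=O)c1ccc(O[Si](C)(C)C(C)(C)C)cc1O[Si](C)(C)C(C)(C)C | intermediate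
34 | undeca-O-TBS-lophirachalcone (32 with Cl replaced by (E)-3-[2,4-bis(TBSO)phenyl]-3-oxoprop-1-enyl) | O=C(/C=C/c1ccc2c(c1)[C@@H]([C@H](c1ccc(O[Si](C)(C)C(C)(C)C)cc1O[Si](C)(C)C(C)(C)C)c1cc([C@@H]3O[C@H](c4ccc(O[Si](C)(C)C(C)(C)C)cc4)[C@@H](C(=O)c4ccc(O[Si](C)(C)C(C)(C)C)cc4O[Si](C)(C)C(C)(C)C)[C@@H]3Cc3ccc(O[Si](C)(C)C(C)(C)C)cc3)c(O[Si](C)(C)C(C)(C)C)cc1O[Si](C)(C)C(C)(C)C)[C@H](c1ccc(O[Si](C)(C)C(C)(C)C)cc1)O2)c1ccc(O[Si](C)(C)C(C)(C)C)cc1O[Si](C)(C)C(C)(C)C | intermediate
35 | lophirachalcone (2R,3R; Cm R; 2′R,3′S,4′S,5′S) | O=C(/C=C/c1ccc2c(c1)[C@@H]([C@H](c1ccc(O)cc1O)c1cc([C@@H]3O[C@H](c4ccc(O)cc4)[C@@H](C(=O)c4ccc(O)cc4O)[C@@H]3Cc3ccc(O)cc3)c(O)cc1O)[C@H](c1ccc(O)cc1)O2)c1ccc(O)cc1O | target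

## Step count and risks

Total step count: 22. Longest linear sequence: 16 steps (steps 1, 3, 4, 7, 9, 10, 11, 13, 14, 15, 16, 17, 18, 19, 21, 22).

**Step 15 (key step).** The most likely failure is loss of configurational memory at C2′: the doubly oxygenated ring F can stabilize a free benzylic cation, so the 2′,3′-cis relationship erodes. The C3′ ketone may also divert the Lewis acid and open the ring in the wrong sense. The fallback changes the order of events and the substrate class. It sets out from 23: reduction with NaBH4 (THF/MeOH, 0 °C) should give, after lactonization onto the cis ester, the ketone-free, lactone-fused cyclopropane methyl 6-(ArL)-2-oxo-4-[4-(TBSO)phenyl]-3-oxabicyclo[3.1.0]hexane-1-carboxylate F1. Its (3+2) annulation with 24 under Sn(OTf)2 then has a single chelating acceptor pair and a rigid framework that keeps the leaving carbon next to C2′. It comes back to the route at 27.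

**Step 7.** The arylacetaldehyde may self-condense faster than it is intercepted, and facial control at Cm may be poor, because the enamine and the quinone methide are both hindered.

**Step 14.** Michael addition to the electron-rich, ortho-substituted enone may be slow and reversible, with weak enantiofacial discrimination by the ion pair. The fallback moves the asymmetric step to iminium catalysis. It sets out from 18: Heck reaction with acrolein (Pd(OAc)2, P(o-tol)3, Et3N) gives (E)-3-(ArL)prop-2-enal F2. Cyclopropanation with 22 under (S)-α,α-diphenylprolinol trimethylsilyl ether and 2,6-lutidine gives dimethyl 2-(ArL)-3-formylcyclopropane-1,1-dicarboxylate F3. Addition of 14 at −78 °C and lactonization lead to the lactone-fused cyclopropane F1, which is annulated with 24 as in the fallback for step 15. It comes back to the route at 27.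

**Step 17.** Hydrogenolysis may not stop at the lactone: the ring benzylic C–O bonds (C2′–O1′, C5′–O1′, C2–O1) and the aryl chloride can be cleaved competitively. The fallback avoids hydrogen and the lactone altogether. It sets out from 25: condensation with tosylhydrazide (EtOH, 60 °C) gives the tosylhydrazone of 25 F4. Reduction with catecholborane followed by NaOAc·3H2O at reflux gives dimethyl 2′-(ArL)-3′-[4-(TBSO)benzyl]-5′-[4-(TBSO)phenyl]oxolane-4′,4′-dicarboxylate F5. Mono-hydrolysis with Me3SnOH (1,2-dichloroethane, 70 °C) gives the malonic half-acid of F5 F6, and heating in toluene comes back to the route at 29.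

**Step 21.** Oxidative addition into the electron-rich aryl chloride may be slow enough for the vinyl ketone to polymerize or for the β-alkoxy ketone of ring G to open. The fallback separates C–C coupling from enone formation. It sets out from 32: Suzuki–Miyaura vinylation (potassium vinyltrifluoroborate, Pd(OAc)2, SPhos, Cs2CO3, THF/H2O) gives the ring B styrene F7 (32 with Cl replaced by vinyl). Cross-metathesis of F7 with 33 (second-generation Hoveyda–Grubbs catalyst, CH2Cl2, 40 °C) comes back to the route at 34.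

## Further compounds

F1 | step 15 | methyl 6-(ArL)-2-oxo-4-[4-(TBSO)phenyl]-3-oxabicyclo[3.1.0]hexane-1-carboxylate (C4 epimers) | Clc1ccc2c(c1)[C@@H]([C@H](c1ccc(O[Si](C)(C)C(C)(C)C)cc1O[Si](C)(C)C(C)(C)C)c1cc([C@@H]3[C@@H](C5c4ccc(O[Si](C)(C)C(C)(C)C)cc4)[C@]3(C(=O)O5)C(=O)OC)c(O[Si](C)(C)C(C)(C)C)cc1O[Si](C)(C)C(C)(C)C)[C@H](c1ccc(O[Si](C)(C)C(C)(C)C)cc1)O2
F2 | step 14 | (E)-3-(ArL)prop-2-enal | Clc1ccc2c(c1)[C@@H]([C@H](c1ccc(O[Si](C)(C)C(C)(C)C)cc1O[Si](C)(C)C(C)(C)C)c1cc(/C=C/C=O)c(O[Si](C)(C)C(C)(C)C)cc1O[Si](C)(C)C(C)(C)C)[C@H](c1ccc(O[Si](C)(C)C(C)(C)C)cc1)O2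
F3 | step 14 | dimethyl 2-(ArL)-3-formylcyclopropane-1,1-dicarboxylate (aryl and formyl trans) | Clc1ccc2c(c1)[C@@H]([C@H](c1ccc(O[Si](C)(C)C(C)(C)C)cc1O[Si](C)(C)C(C)(C)C)c1cc([C@@H]3[C@@H](C=O)C3(C(=O)OC)C(=O)OC)c(O[Si](C)(C)C(C)(C)C)cc1O[Si](C)(C)C(C)(C)C)[C@H](c1ccc(O[Si](C)(C)C(C)(C)C)cc1)O2
F4 | step 17 | tosylhydrazone of 25 | Clc1ccc2c(c1)[C@@H]([C@H](c1ccc(O[Si](C)(C)C(C)(C)C)cc1O[Si](C)(C)C(C)(C)C)c1cc([C@@H]3O[C@H](c4ccc(O[Si](C)(C)C(C)(C)C)cc4)C(C(=O)OC)(C(=O)OC)[C@@H]3C(=NNS(=O)(=O)c3ccc(C)cc3)c3ccc(O[Si](C)(C)C(C)(C)C)cc3)c(O[Si](C)(C)C(C)(C)C)cc1O[Si](C)(C)C(C)(C)C)[C@H](c1ccc(O[Si](C)(C)C(C)(C)C)cc1)O2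
F5 | step 17 | dimethyl 2′-(ArL)-3′-[4-(TBSO)benzyl]-5′-[4-(TBSO)phenyl]oxolane-4′,4′-dicarboxylate | Clc1ccc2c(c1)[C@@H]([C@H](c1ccc(O[Si](C)(C)C(C)(C)C)cc1O[Si](C)(C)C(C)(C)C)c1cc([C@@H]3O[C@H](c4ccc(O[Si](C)(C)C(C)(C)C)cc4)C(C(=O)OC)(C(=O)OC)[C@@H]3Cc3ccc(O[Si](C)(C)C(C)(C)C)cc3)c(O[Si](C)(C)C(C)(C)C)cc1O[Si](C)(C)C(C)(C)C)[C@H](c1ccc(O[Si](C)(C)C(C)(C)C)cc1)O2
F6 | step 17 | malonic half-acid of F5 (C4′ unassigned) | Clc1ccc2c(c1)[C@@H]([C@H](c1ccc(O[Si](C)(C)C(C)(C)C)cc1O[Si](C)(C)C(C)(C)C)c1cc([C@@H]3O[C@H](c4ccc(O[Si](C)(C)C(C)(C)C)cc4)C(C(=O)O)(C(=O)OC)[C@@H]3Cc3ccc(O[Si](C)(C)C(C)(C)C)cc3)c(O[Si](C)(C)C(C)(C)C)cc1O[Si](C)(C)C(C)(C)C)[C@H](c1ccc(O[Si](C)(C)C(C)(C)C)cc1)O2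
F7 | step 21 | ring B styrene (32 with Cl replaced by vinyl) | C=Cc1ccc2c(c1)[C@@H]([C@H](c1ccc(O[Si](C)(C)C(C)(C)C)cc1O[Si](C)(C)C(C)(C)C)c1cc([C@@H]3O[C@H](c4ccc(O[Si](C)(C)C(C)(C)C)cc4)[C@@H](C(=O)c4ccc(O[Si](C)(C)C(C)(C)C)cc4O[Si](C)(C)C(C)(C)C)[C@@H]3Cc3ccc(O[Si](C)(C)C(C)(C)C)cc3)c(O[Si](C)(C)C(C)(C)C)cc1O[Si](C)(C)C(C)(C)C)[C@H](c1ccc(O[Si](C)(C)C(C)(C)C)cc1)O2
A1 | alternative 1 | [(2S,3S,4S,5R)-5-[2,4-bis(TBSO)phenyl]-4-[4-(TBSO)benzyl]-2-[4-(TBSO)phenyl]oxolan-3-yl][2,4-bis(TBSO)phenyl]methanone (ring G-bearing resorcinol ether) | CC(C)(C)[Si](C)(C)Oc1ccc([C@@H]2O[C@H](c3ccc(O[Si](C)(C)C(C)(C)C)cc3)[C@@H](C(=O)c3ccc(O[Si](C)(C)C(C)(C)C)cc3O[Si](C)(C)C(C)(C)C)[C@@H]2Cc2ccc(O[Si](C)(C)C(C)(C)C)cc2)c(O[Si](C)(C)C(C)(C)C)c1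
A2 | alternative 1 | 2-{[trans-5-chloro-2-[4-(TBSO)phenyl]-2,3-dihydro-1-benzofuran-3-yl](hydroxy)methyl}-5-(TBSO)phenol (ring configuration as in 18; carbinol epimers) | Clc1ccc2c(c1)[C@@H](C(O)c1ccc(O[Si](C)(C)C(C)(C)C)cc1O)[C@H](c1ccc(O[Si](C)(C)C(C)(C)C)cc1)O2
A3 | alternative 2 | 3-[4-(TBSO)benzyl]-4-[2,4-bis(TBSO)benzoyl]-5-[4-(TBSO)phenyl]oxolan-2-one (3,4-trans, 4,5-trans; configuration as in ring G of 35) | O=C1O[C@H](c2ccc(O[Si](C)(C)C(C)(C)C)cc2)[C@@H](C(=O)c2ccc(O[Si](C)(C)C(C)(C)C)cc2O[Si](C)(C)C(C)(C)C)[C@@H]1Cc1ccc(O[Si](C)(C)C(C)(C)C)cc1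
A4 | alternative 3 | trans-2-[2,4-bis(TBSO)phenyl]-3-[4-(TBSO)phenyl]oxirane (one enantiomer drawn) | CC(C)(C)[Si](C)(C)Oc1ccc([C@H]2O[C@@H]2c2ccc(O[Si](C)(C)C(C)(C)C)cc2)c(O[Si](C)(C)C(C)(C)C)c1
A5 | alternative 3 | (E)-1-[2,4-bis(TBSO)phenyl]-4-[4-(TBSO)phenyl]but-2-en-1-one | O=C(/C=C/Cc1ccc(O[Si](C)(C)C(C)(C)C)cc1)c1ccc(O[Si](C)(C)C(C)(C)C)cc1O[Si](C)(C)C(C)(C)C
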